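**Plan**

- Retrosynthesis: cut the C8 ester, then the O5–C10 bond of the C5–O–C10 bridge (transannular capture of a C10 cation in a ten-membered ring), then C4–C5 of that carbocycle (Nozaki–Hiyama–Kishi), then the lactone at O–C6 and C11–C12, then C7–C8 (aldol).
- Enabling feature: the α-methylene-γ-butyrolactone O–C12(=O)–C11(=C13)–C7–C6 is CO2 laid across a vinylic C11 and a carbinol C6 whose neighbour C5 also bears oxygen. An open-chain C11 alkenyl triflate carrying a C5–C6 epoxide can therefore take up CO2 and close the lactone in one operation, and the epoxide oxygen survives as O5, the later ether bridge.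
- Forward order: open chain (C8–C10 and C1–C3 from linalool, C5–C7 and C11 from a butenoyl imide, C13 from MeMgBr) → lactone (step 11) → ten-membered carbocycle (C4–C5) → both seven-membered oxa-rings A and B at once by O5–C10 bond formation → C8 ester.
- Stereochemistry: C7 and C8 from an Evans syn-aldol; C6 from a hydroxyl-directed epoxidation followed by inversion in the lactonisation; C5 from Felkin–Anh addition in the ring closure; C10 forced by the one-atom bridge; the side-chain centre from a palladium-catalysed asymmetric allylic etherification.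

Key step: step 11

Germacrane numbering (C1–C15) is used for the core throughout.
Assumption 1: the stereocentre of commercial (R)-(−)-linalool becomes C10, which is ionised and re-formed in step 16, so neither its sense nor its optical purity reaches the target; it only keeps the intermediates single diastereomers.
Assumption 2: in step 17 the (R,R)-ligand is taken to give the (S)-ether; should the sense prove opposite, the (S,S)-ligand is used.

**Route**

Step 1
Reactants: 1 (R)-(−)-linalool [(3R)-3,7-dimethylocta-1,6-dien-3-ol]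
Product: 2 (3R)-3,7-dimethyl-3-(triethylsilyloxy)octa-1,6-diene
Conditions: TESOTf, 2,6-lutidine, CH2Cl2, 0 °C
Reagents that add atoms: triethylsilyl trifluoromethanesulfonate, CC[Si](CC)(CC)OS(=O)(=O)C(F)(F)F
Why: Silyl ether formation with the reactive silyl triflate masks the hindered tertiary allylic alcohol, whose oxygen is the group that leaves in step 16.

Step 2
Reactants: 2 (3R)-3,7-dimethyl-3-(triethylsilyloxy)octa-1,6-diene
Product: 4 (3R)-3,7-dimethyl-3-(triethylsilyloxy)oct-6-en-1-ol, via B-alkyl-9-BBN adduct 3 (not isolated)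
Conditions: 9-BBN, THF, 0 °C to rt; then NaOH, H2O2, 0 °C
Reagents that add atoms: hydrogen peroxide, OO
Why: Anti-Markovnikov hydroboration–oxidation with the bulky 9-BBN should touch only the monosubstituted vinyl group and spare the trisubstituted alkene, giving the primary alcohol that becomes C8.

Step 3
Reactants: 4 (3R)-3,7-dimethyl-3-(triethylsilyloxy)oct-6-en-1-ol
Product: 5 (3R)-3,7-dimethyl-3-(triethylsilyloxy)oct-6-enal
Conditions: Dess–Martin periodinane, CH2Cl2, 0 °C to rt
Reagents that add atoms: none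
Why: Dess–Martin oxidation stops at the aldehyde and is mild enough for the silyl ether, and the quaternary β-carbon rules out elimination to an enal.

Step 4
Reactants: 6 but-3-enoic acid; 7 (S)-4-benzyloxazolidin-2-one
Product: 9 (S)-4-benzyl-3-(but-3-enoyl)oxazolidin-2-one, via mixed pivalic anhydride 8 (not isolated)
Conditions: PivCl, Et3N, THF, −20 °C; then 7, LiCl, −20 °C to rt
Reagents that add atoms: none
Why: N-Acylation of the oxazolidinone through the mixed pivalic anhydride loads the auxiliary under conditions that should not move the β,γ-double bond into conjugation.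

Step 5
Reactants: 9 (S)-4-benzyl-3-(but-3-enoyl)oxazolidin-2-one; 5 (3R)-3,7-dimethyl-3-(triethylsilyloxy)oct-6-enal
Product: 11 (S)-4-benzyl-3-[(2S,3R,5R)-2-ethenyl-3-hydroxy-5,9-dimethyl-5-(triethylsilyloxy)dec-8-enoyl]oxazolidin-2-one, via Z boron enolate 10 (not isolated)
Conditions: Bu2BOTf, Et3N, CH2Cl2, −78 to 0 °C; then 5, −78 to 0 °C; pH 7 buffer, MeOH, H2O2
Reagents that add atoms: none
Why: Evans syn-aldol reaction, in which the Z-boron enolate adds at its α-carbon through a closed Zimmerman–Traxler chair on the face away from the benzyl group, which should set C7 and C8 in the absolute sense of the target (C11 and O8 anti along the C6–C9 chain).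

Step 6
Reactants: 11 (S)-4-benzyl-3-[(2S,3R,5R)-2-ethenyl-3-hydroxy-5,9-dimethyl-5-(triethylsilyloxy)dec-8-enoyl]oxazolidin-2-one
Product: 12 (2S,3R,5R)-2-ethenyl-3-hydroxy-N-methoxy-N,5,9-trimethyl-5-(triethylsilyloxy)dec-8-enamide
Conditions: MeNH(OMe)·HCl, Me3Al, CH2Cl2, −20 to 0 °C
Reagents that add atoms: N,O-dimethylhydroxylamine hydrochloride, CNOC.Cl
Why: Aluminium-amide transamidation to the Weinreb amide is assisted by the free β-hydroxyl and releases the auxiliary without epimerising C7.

Step 7
Reactants: 12 (2S,3R,5R)-2-ethenyl-3-hydroxy-N-methoxy-N,5,9-trimethyl-5-(triethylsilyloxy)dec-8-enamide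
Product: 13 (2R,3R,5R)-3-hydroxy-N-methoxy-N,5,9-trimethyl-2-[(2R)-oxiran-2-yl]-5-(triethylsilyloxy)dec-8-enamide
Conditions: VO(acac)2 (5 mol %), t-BuOOH, CH2Cl2, 0 °C to rt
Reagents that add atoms: tert-butyl hydroperoxide, CC(C)(C)OO
Why: Hydroxyl-directed vanadium-catalysed epoxidation of the homoallylic alcohol should pass through a chair-like vanadate ester with the C9 chain and the C11 amide both equatorial and the allylic hydrogen eclipsing the vinyl group, which delivers oxygen anti to C11 and syn to O8 (the 6R epoxide) and leaves the remote, undirected trisubstituted alkene alone.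

Step 8
Reactants: 13 (2R,3R,5R)-3-hydroxy-N-methoxy-N,5,9-trimethyl-2-[(2R)-oxiran-2-yl]-5-(triethylsilyloxy)dec-8-enamide
Product: 14 (2S,3R,5R)-N-methoxy-N,5,9-trimethyl-2-[(2R)-oxiran-2-yl]-3,5-bis(triethylsilyloxy)dec-8-enamide
Conditions: TESOTf, 2,6-lutidine, CH2Cl2, −78 °C
Reagents that add atoms: triethylsilyl trifluoromethanesulfonate, CC[Si](CC)(CC)OS(=O)(=O)C(F)(F)F
Why: Silyl ether formation at low temperature masks O8 for the organometallic and base steps without opening the epoxide (the C2 descriptor changes only through priority).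

Step 9
Reactants: 14 (2S,3R,5R)-N-methoxy-N,5,9-trimethyl-2-[(2R)-oxiran-2-yl]-3,5-bis(triethylsilyloxy)dec-8-enamide
Product: 15 (3S,4R,6R)-6,10-dimethyl-3-[(2R)-oxiran-2-yl]-4,6-bis(triethylsilyloxy)undec-9-en-2-one
Conditions: MeMgBr, THF, −78 to −20 °C
Reagents that add atoms: methylmagnesium bromide, C[Mg]Br
Why: Weinreb ketone synthesis, in which the chelated tetrahedral magnesium adduct holds until work-up so that the reaction stops at the methyl ketone, and a copper-free Grignard reagent at low temperature should not open the terminal epoxide.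

Step 10
Reactants: 15 (3S,4R,6R)-6,10-dimethyl-3-[(2R)-oxiran-2-yl]-4,6-bis(triethylsilyloxy)undec-9-en-2-one
Product: 17 (3S,4R,6R)-6,10-dimethyl-3-[(2R)-oxiran-2-yl]-4,6-bis(triethylsilyloxy)undeca-1,9-dien-2-yl trifluoromethanesulfonate, via potassium enolate 16 (not isolated)
Conditions: KHMDS, THF, −78 °C; then PhNTf2, −78 °C
Reagents that add atoms: N-phenylbis(trifluoromethanesulfonimide), O=S(=O)(N(c1ccccc1)S(=O)(=O)C(F)(F)F)C(F)(F)F
Why: Kinetic deprotonation with a hindered amide base should occur at the methyl group and not at the crowded C7 methine, and O-triflation of that enolate (enol triflate formation) gives the 1,1-disubstituted alkenyl triflate that is the latent C11 nucleophile.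

Step 11
Reactants: 17 (3S,4R,6R)-6,10-dimethyl-3-[(2R)-oxiran-2-yl]-4,6-bis(triethylsilyloxy)undeca-1,9-dien-2-yl trifluoromethanesulfonate
Product: 19 (4S,5S)-4-[(1R,3R)-3,7-dimethyl-1,3-bis(triethylsilyloxy)oct-6-en-1-yl]-5-(hydroxymethyl)-3-methylideneoxolan-2-one, via epoxy acrylate carboxylate 18 (not isolated)
Conditions: NiBr2(bpy) (10 mol %), Mn powder, CO2 (1 atm), DMA, 25 °C, then 50 °C; aq. citric acid work-up
Reagents that add atoms: carbon dioxide, O=C=O
Why: Proposed new method: zerovalent nickel (from NiBr2(bpy) and Mn) should insert into the C11–OTf bond, reduction to the monovalent alkenylnickel species is followed by CO2 insertion (C11–C12 bond), and the metal carboxylate 18, held two atoms from C6, should open the epoxide, activated by the divalent manganese salts, to form the O–C6 bond, so that CO2 is annulated as the O–C(=O) unit across C11 and C6 in a formal (3+2) sense. The closest known reaction types are the nickel- and cobalt-catalysed reductive carboxylation of alkenyl triflates with CO2 and the cyclisation of γ,δ-epoxy carboxylates to γ-lactones; what is new is their coupling in one operation on a homoallylic epoxide. The only ring closed is the γ-lactone, by intramolecular SN2 (5-exo-tet) opening of the epoxide at C6 and not 6-endo attack at the terminal C5, which the short rigid acrylate tether and the exo preference of epoxide openings should secure. C6 is the only stereocentre touched and is inverted (6R epoxide to 6S lactone), so the trans relation of H6 and H7 follows from the epoxide set in step 7, while C7 and C8 are spectators and the epoxide oxygen is kept as the C5 hydroxyl. The step needs chemoselective activation of the C–OTf bond beside an epoxide, two silyl ethers and an alkene, which the non-basic room-temperature conditions should allow. It is run on the open chain because backside attack at C6 leading to a trans-fused lactone needs a C5–C6–C7–C8 torsion well above 100°, which a chain adopts freely but the later seven-membered ring could not.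

Step 12
Reactants: 19 (4S,5S)-4-[(1R,3R)-3,7-dimethyl-1,3-bis(triethylsilyloxy)oct-6-en-1-yl]-5-(hydroxymethyl)-3-methylideneoxolan-2-one
Product: 21 (4R,6R)-6-[(2S,3S)-2-(hydroxymethyl)-4-methylidene-5-oxooxolan-3-yl]-4-methyl-4,6-bis(triethylsilyloxy)hexanal, via vicinal diol 20 (not isolated)
Conditions: OsO4 (2 mol %), NaIO4, 2,6-lutidine, dioxane–H2O, rt
Reagents that add atoms: sodium periodate, [Na+].[O-]I(=O)(=O)=O; osmium tetroxide (catalytic oxygen carrier), O=[Os](=O)(=O)=O
Why: Lemieux–Johnson oxidation, in which catalytic OsO4 should dihydroxylate the electron-rich trisubstituted alkene in preference to the electron-poor α-methylene lactone and periodate cleaves the diol to unveil the C3 aldehyde.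

Step 13
Reactants: 21 (4R,6R)-6-[(2S,3S)-2-(hydroxymethyl)-4-methylidene-5-oxooxolan-3-yl]-4-methyl-4,6-bis(triethylsilyloxy)hexanal
Product: 22 methyl (2Z,6R,8R)-8-[(2S,3S)-2-(hydroxymethyl)-4-methylidene-5-oxooxolan-3-yl]-2-iodo-6-methyl-6,8-bis(triethylsilyloxy)oct-2-enoate
Conditions: Ph3P=CHCO2Me, N-iodosuccinimide, CH2Cl2, −20 °C; then K2CO3, 21, −20 °C to rt
Reagents that add atoms: methyl (triphenylphosphoranylidene)acetate, COC(=O)C=P(c1ccccc1)(c1ccccc1)c1ccccc1; N-iodosuccinimide, O=C1CCC(=O)N1I
Why: Wittig olefination with the stabilised α-iodo ylide made in the flask should give the (Z)-2-iodo-2-enoate (iodine cis to the C2 chain, ester trans), which fixes the geometry that the C3=C4 bond needs inside ring A.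

Step 14
Reactants: 22 methyl (2Z,6R,8R)-8-[(2S,3S)-2-(hydroxymethyl)-4-methylidene-5-oxooxolan-3-yl]-2-iodo-6-methyl-6,8-bis(triethylsilyloxy)oct-2-enoate
Product: 23 methyl (2Z,6R,8R)-8-[(2S,3S)-2-formyl-4-methylidene-5-oxooxolan-3-yl]-2-iodo-6-methyl-6,8-bis(triethylsilyloxy)oct-2-enoate
Conditions: Dess–Martin periodinane, CH2Cl2, 0 °C
Reagents that add atoms: none
Why: Dess–Martin oxidation turns the primary C5 alcohol into the aldehyde under non-basic conditions that should not epimerise the α-acyloxy centre C6.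

Step 15
Reactants: 23 methyl (2Z,6R,8R)-8-[(2S,3S)-2-formyl-4-methylidene-5-oxooxolan-3-yl]-2-iodo-6-methyl-6,8-bis(triethylsilyloxy)oct-2-enoate
Product: 24 methyl (3E,5R,6S,7S,8R,10R)-5-hydroxy-8,10-bis(triethylsilyloxy)germacra-3,11(13)-dien-12,6-olid-15-oate
Conditions: CrCl2 (excess), NiCl2 (cat.), DMSO, rt, high dilution (about 2 mM)
Reagents that add atoms: none
Why: Nozaki–Hiyama–Kishi reaction, in which the alkenylchromium species from the activated alkenyl iodide adds chemoselectively to the aldehyde and closes the ten-membered carbocycle at C4–C5 with retention of alkene geometry, and Felkin–Anh attack anti to the C6–O bond should favour the 5R alcohol (O5 anti to O6).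

Step 16
Reactants: 24 methyl (3E,5R,6S,7S,8R,10R)-5-hydroxy-8,10-bis(triethylsilyloxy)germacra-3,11(13)-dien-12,6-olid-15-oate
Product: 26 methyl (5R,6S,7R,8R,10S)-8-hydroxy-5,10-epoxygermacra-3,11(13)-dien-12,6-olid-15-oate, via triol 25 (not isolated)
Conditions: HF·pyridine, THF, 0 °C to rt; evaporate; then TfOH (5 mol %), CH2Cl2, −20 to 0 °C
Reagents that add atoms: none
Why: After fluoride desilylation, acid should ionise the tertiary C10 alcohol and O5 captures the cation across the ring (transannular SN1 etherification), closing rings A and B together, and because a one-atom bridge can span C5 and C10 only on the face of O5 the new C10 centre is forced into the target configuration whatever it was before.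

Step 17
Reactants: 27 2-methyl-2-vinyloxirane (racemic isoprene monoepoxide); 28 4-methoxybenzyl alcohol
Product: 29 (2S)-2-[(4-methoxyphenyl)methoxy]-2-methylbut-3-en-1-ol
Conditions: Pd2(dba)3·CHCl3 (1 mol %), (R,R)-N,N'-(cyclohexane-1,2-diyl)bis[2-(diphenylphosphino)benzamide] (3 mol %), Et3B (1 mol %), CH2Cl2, rt
Reagents that add atoms: none
Why: Palladium-catalysed dynamic kinetic asymmetric allylic etherification (Tsuji–Trost type), in which both epoxide enantiomers ionise to interconverting π-allyl palladium alkoxides, the borane co-catalyst delivers the alcohol to the more substituted terminus, and the chiral diphosphine should set the tertiary ether centre as S.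

Step 18
Reactants: 29 (2S)-2-[(4-methoxyphenyl)methoxy]-2-methylbut-3-en-1-ol
Product: 31 (2S)-2-[(4-methoxyphenyl)methoxy]-2-methylbut-3-enoic acid, via aldehyde 30 (not isolated)
Conditions: TEMPO (cat.), PhI(OAc)2, MeCN–H2O, rt
Reagents that add atoms: water, O
Why: TEMPO-catalysed oxidation takes the primary alcohol through the aldehyde hydrate to the acid without touching the vinyl group or the benzyl ether, and the quaternary centre cannot epimerise.

Step 19
Reactants: 31 (2S)-2-[(4-methoxyphenyl)methoxy]-2-methylbut-3-enoic acid; 26 methyl (5R,6S,7R,8R,10S)-8-hydroxy-5,10-epoxygermacra-3,11(13)-dien-12,6-olid-15-oate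
Product: 33 methyl (5R,6S,7R,8R,10S)-8-{(2S)-2-[(4-methoxyphenyl)methoxy]-2-methylbut-3-enoyloxy}-5,10-epoxygermacra-3,11(13)-dien-12,6-olid-15-oate, via mixed trichlorobenzoic anhydride 32 (not isolated)
Conditions: 2,4,6-trichlorobenzoyl chloride, Et3N, THF, rt; then 26, DMAP, toluene, rt
Reagents that add atoms: none
Why: Yamaguchi esterification through the mixed anhydride and DMAP is the standard answer to a hindered secondary alcohol and a quaternary α-alkoxy acid, the masked tertiary hydroxyl leaves O8 as the only acylation site, and C8 is retained.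

Step 20
Reactants: 33 methyl (5R,6S,7R,8R,10S)-8-{(2S)-2-[(4-methoxyphenyl)methoxy]-2-methylbut-3-enoyloxy}-5,10-epoxygermacra-3,11(13)-dien-12,6-olid-15-oate
Product: 34 CNP0325750.1 (the target)
Conditions: DDQ, CH2Cl2–pH 7 buffer, 0 °C
Reagents that add atoms: none
Why: Oxidative cleavage of the 4-methoxybenzyl ether by DDQ (benzylic hydride abstraction, then hydrolysis) should leave the electron-poor alkenes, the lactone and the esters untouched and releases the tertiary alcohol of the target.

**Compound list**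

1 | (R)-(−)-linalool, (3R)-3,7-dimethylocta-1,6-dien-3-ol | C=C[C@](C)(O)CCC=C(C)C | starting material
2 | (3R)-3,7-dimethyl-3-(triethylsilyloxy)octa-1,6-diene | C=C[C@](C)(O[Si](CC)(CC)CC)CCC=C(C)C | intermediate
3 | 9-[(3S)-3,7-dimethyl-3-(triethylsilyloxy)oct-6-en-1-yl]-9-borabicyclo[3.3.1]nonane (same spatial arrangement as 2; descriptor changes by priority) | B1(CC[C@](C)(O[Si](CC)(CC)CC)CCC=C(C)C)C2CCCC1CCC2 | intermediate
4 | (3R)-3,7-dimethyl-3-(triethylsilyloxy)oct-6-en-1-ol | OCC[C@](C)(O[Si](CC)(CC)CC)CCC=C(C)C | intermediate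
5 | (3R)-3,7-dimethyl-3-(triethylsilyloxy)oct-6-enal | O=CC[C@](C)(O[Si](CC)(CC)CC)CCC=C(C)C | intermediate
6 | but-3-enoic acid | C=CCC(=O)O | starting material
7 | (S)-4-benzyloxazolidin-2-one | O=C1OC[C@H](Cc2ccccc2)N1 | starting material
8 | but-3-enoic pivalic anhydride | C=CCC(=O)OC(=O)C(C)(C)C | intermediate
9 | (S)-4-benzyl-3-(but-3-enoyl)oxazolidin-2-one | C=CCC(=O)N1[C@@H](Cc2ccccc2)COC1=O | intermediate
10 | Z-(O)-dibutylboron dienolate of 9 | C=C/C=C(\OB(CCCC)CCCC)N1[C@@H](Cc2ccccc2)COC1=O | intermediate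
11 | (S)-4-benzyl-3-[(2S,3R,5R)-2-ethenyl-3-hydroxy-5,9-dimethyl-5-(triethylsilyloxy)dec-8-enoyl]oxazolidin-2-one | O=C1OC[C@H](Cc2ccccc2)N1C(=O)[C@@H](C=C)[C@H](O)C[C@](C)(O[Si](CC)(CC)CC)CCC=C(C)C | intermediate
12 | (2S,3R,5R)-2-ethenyl-3-hydroxy-N-methoxy-N,5,9-trimethyl-5-(triethylsilyloxy)dec-8-enamide | CON(C)C(=O)[C@@H](C=C)[C@H](O)C[C@](C)(O[Si](CC)(CC)CC)CCC=C(C)C | intermediate
13 | (2R,3R,5R)-3-hydroxy-N-methoxy-N,5,9-trimethyl-2-[(2R)-oxiran-2-yl]-5-(triethylsilyloxy)dec-8-enamide | CON(C)C(=O)[C@@H]([C@@H]1CO1)[C@H](O)C[C@](C)(O[Si](CC)(CC)CC)CCC=C(C)C | intermediate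
14 | (2S,3R,5R)-N-methoxy-N,5,9-trimethyl-2-[(2R)-oxiran-2-yl]-3,5-bis(triethylsilyloxy)dec-8-enamide | CON(C)C(=O)[C@@H]([C@@H]1CO1)[C@H](O[Si](CC)(CC)CC)C[C@](C)(O[Si](CC)(CC)CC)CCC=C(C)C | intermediate
15 | (3S,4R,6R)-6,10-dimethyl-3-[(2R)-oxiran-2-yl]-4,6-bis(triethylsilyloxy)undec-9-en-2-one | CC(=O)[C@@H]([C@@H]1CO1)[C@H](O[Si](CC)(CC)CC)C[C@](C)(O[Si](CC)(CC)CC)CCC=C(C)C | intermediate
16 | potassium (3S,4R,6R)-6,10-dimethyl-3-[(2R)-oxiran-2-yl]-4,6-bis(triethylsilyloxy)undeca-1,9-dien-2-olate | C=C([O-])[C@@H]([C@@H]1CO1)[C@H](O[Si](CC)(CC)CC)C[C@](C)(O[Si](CC)(CC)CC)CCC=C(C)C.[K+] | intermediate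
17 | (3S,4R,6R)-6,10-dimethyl-3-[(2R)-oxiran-2-yl]-4,6-bis(triethylsilyloxy)undeca-1,9-dien-2-yl trifluoromethanesulfonate | C=C(OS(=O)(=O)C(F)(F)F)[C@@H]([C@@H]1CO1)[C@H](O[Si](CC)(CC)CC)C[C@](C)(O[Si](CC)(CC)CC)CCC=C(C)C | intermediate
18 | (3S,4R,6R)-6,10-dimethyl-2-methylidene-3-[(2R)-oxiran-2-yl]-4,6-bis(triethylsilyloxy)undec-9-enoate (metal carboxylate) | C=C(C(=O)[O-])[C@@H]([C@@H]1CO1)[C@H](O[Si](CC)(CC)CC)C[C@](C)(O[Si](CC)(CC)CC)CCC=C(C)C | intermediate
19 | (4S,5S)-4-[(1R,3R)-3,7-dimethyl-1,3-bis(triethylsilyloxy)oct-6-en-1-yl]-5-(hydroxymethyl)-3-methylideneoxolan-2-one | C=C1C(=O)O[C@H](CO)[C@H]1[C@H](O[Si](CC)(CC)CC)C[C@](C)(O[Si](CC)(CC)CC)CCC=C(C)C | intermediate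
20 | (4S,5S)-4-[(1R,3R)-6,7-dihydroxy-3,7-dimethyl-1,3-bis(triethylsilyloxy)octyl]-5-(hydroxymethyl)-3-methylideneoxolan-2-one (both C6' epimers) | C=C1C(=O)O[C@H](CO)[C@H]1[C@H](O[Si](CC)(CC)CC)C[C@](C)(O[Si](CC)(CC)CC)CCC(O)C(C)(C)O | intermediate
21 | (4R,6R)-6-[(2S,3S)-2-(hydroxymethyl)-4-methylidene-5-oxooxolan-3-yl]-4-methyl-4,6-bis(triethylsilyloxy)hexanal | C=C1C(=O)O[C@H](CO)[C@H]1[C@H](O[Si](CC)(CC)CC)C[C@](C)(O[Si](CC)(CC)CC)CCC=O | intermediate
22 | methyl (2Z,6R,8R)-8-[(2S,3S)-2-(hydroxymethyl)-4-methylidene-5-oxooxolan-3-yl]-2-iodo-6-methyl-6,8-bis(triethylsilyloxy)oct-2-enoate | C=C1C(=O)O[C@H](CO)[C@H]1[C@H](O[Si](CC)(CC)CC)C[C@](C)(O[Si](CC)(CC)CC)CC/C=C(\I)C(=O)OC | intermediate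
23 | methyl (2Z,6R,8R)-8-[(2S,3S)-2-formyl-4-methylidene-5-oxooxolan-3-yl]-2-iodo-6-methyl-6,8-bis(triethylsilyloxy)oct-2-enoate | C=C1C(=O)O[C@H](C=O)[C@H]1[C@H](O[Si](CC)(CC)CC)C[C@](C)(O[Si](CC)(CC)CC)CC/C=C(\I)C(=O)OC | intermediate
24 | methyl (3E,5R,6S,7S,8R,10R)-5-hydroxy-8,10-bis(triethylsilyloxy)germacra-3,11(13)-dien-12,6-olid-15-oate (ten-membered carbocycle, trans-fused lactone) | O[C@@H]1/C(C(=O)OC)=C\CC[C@@](C)(O[Si](CC)(CC)CC)C[C@@H](O[Si](CC)(CC)CC)[C@H]2C(=C)C(=O)O[C@H]12 | intermediate
25 | methyl (3E,5R,6S,7R,8R,10R)-5,8,10-trihydroxygermacra-3,11(13)-dien-12,6-olid-15-oate | O[C@@H]1/C(C(=O)OC)=C\CC[C@@](C)(O)C[C@@H](O)[C@H]2C(=C)C(=O)O[C@H]12 | intermediate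
26 | methyl (5R,6S,7R,8R,10S)-8-hydroxy-5,10-epoxygermacra-3,11(13)-dien-12,6-olid-15-oate | O[C@@H]1C[C@]2(C)CCC=C(C(=O)OC)[C@@H](O2)[C@H]2OC(=O)C(=C)[C@@H]21 | intermediate
27 | 2-methyl-2-vinyloxirane (racemic) | CC1(C=C)CO1 | starting material
28 | 4-methoxybenzyl alcohol | COc1ccc(CO)cc1 | starting material
29 | (2S)-2-[(4-methoxyphenyl)methoxy]-2-methylbut-3-en-1-ol | C=C[C@](C)(OCc1ccc(OC)cc1)CO | intermediate
30 | (2S)-2-[(4-methoxyphenyl)methoxy]-2-methylbut-3-enal | C=C[C@](C)(OCc1ccc(OC)cc1)C=O | intermediate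
31 | (2S)-2-[(4-methoxyphenyl)methoxy]-2-methylbut-3-enoic acid | C=C[C@](C)(OCc1ccc(OC)cc1)C(=O)O | intermediate
32 | (2S)-2-[(4-methoxyphenyl)methoxy]-2-methylbut-3-enoic 2,4,6-trichlorobenzoic anhydride | C=C[C@](C)(OCc1ccc(OC)cc1)C(=O)OC(=O)c1c(Cl)cc(Cl)cc1Cl | intermediate
33 | methyl (5R,6S,7R,8R,10S)-8-{(2S)-2-[(4-methoxyphenyl)methoxy]-2-methylbut-3-enoyloxy}-5,10-epoxygermacra-3,11(13)-dien-12,6-olid-15-oate | C=C[C@](C)(OCc1ccc(OC)cc1)C(=O)O[C@@H]1C[C@]2(C)CCC=C(C(=O)OC)[C@@H](O2)[C@H]2OC(=O)C(=C)[C@@H]21 | intermediate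
34 | CNP0325750.1, methyl (5R,6S,7R,8R,10S)-8-[(2S)-2-hydroxy-2-methylbut-3-enoyloxy]-5,10-epoxygermacra-3,11(13)-dien-12,6-olid-15-oate | C=C[C@](C)(O)C(=O)O[C@@H]1C[C@]2(C)CCC=C(C(=O)OC)[C@@H](O2)[C@H]2OC(=O)C(=C)[C@@H]21 | target

**Count and risks**

Total step count: 20. Longest linear sequence: 17 steps (steps 1–3, 5–16, 19 and 20).

The three steps most likely to fail:

Step 11 (proposed new method). The alkenylnickel species may be protonated before it captures CO2, the epoxide may be opened reductively or by halide under the metal/Mn conditions, or the carboxylate may attack the terminal C5 instead of C6. The fallback separates the events with known chemistry and sets out from 17. Stannylation with Me3SnSnMe3, Pd(PPh3)4 and LiCl should give trimethyl{(3S,4R,6R)-6,10-dimethyl-3-[(2R)-oxiran-2-yl]-4,6-bis(triethylsilyloxy)undeca-1,9-dien-2-yl}stannane F1. Tin–lithium exchange with MeLi at −78 °C and a CO2 quench then give the lithium salt of 18, which on warming and mildly acidic work-up should close by the same 5-exo epoxide opening. The fallback comes back to the route at 19.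

Step 15. Facial selectivity in the addition to the α-acyloxy aldehyde may be poor inside the forming ring, and chain growth may compete with ring closure. The fallback sets out from 23 and moves the control of C5 from the carbon–carbon bond formation to a reagent-controlled reduction. The ring is closed as before, and the mixture of 24 with its epimer, methyl (3E,5S,6S,7S,8R,10R)-5-hydroxy-8,10-bis(triethylsilyloxy)germacra-3,11(13)-dien-12,6-olid-15-oate F2, is oxidised with Dess–Martin periodinane to the macrocyclic ketone, methyl (3E,6S,7S,8R,10R)-5-oxo-8,10-bis(triethylsilyloxy)germacra-3,11(13)-dien-12,6-olid-15-oate F3. Corey–Bakshi–Shibata reduction (the oxazaborolidine enantiomer matched to the 5R face, catecholborane, −78 °C) should then return the route to 24.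

Step 16. Loss of a proton from the C10 cation, a transannular hydride shift from C5, or acid-promoted migration of the lactone to O8 may outrun capture of the cation by O5. The fallback sets out from 24 and replaces the free cation by a radical–polar crossover on an alkene. Desilylation with HF·pyridine alone gives triol 25, which is isolated. Selective low-temperature dehydration of its tertiary alcohol with bis[α,α-bis(trifluoromethyl)benzyloxy]diphenylsulfur gives methyl (3E,5R,6S,7R,8R)-5,8-dihydroxygermacra-3,10(14),11(13)-trien-12,6-olid-15-oate F4, together with its endocyclic alkene isomers, which should converge on the same product. Cobalt-catalysed hydrogen-atom-transfer hydroalkoxylation of the Mukaiyama type (Co(salen), N-fluoro-2,4,6-trimethylpyridinium triflate, 1,1,3,3-tetramethyldisiloxane) should then form the tertiary ether transannularly. The fallback comes back to the route at 26.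

**Further compounds**

F1 | step 11 | trimethyl{(3S,4R,6R)-6,10-dimethyl-3-[(2R)-oxiran-2-yl]-4,6-bis(triethylsilyloxy)undeca-1,9-dien-2-yl}stannane | C=C([Sn](C)(C)C)[C@@H]([C@@H]1CO1)[C@H](O[Si](CC)(CC)CC)C[C@](C)(O[Si](CC)(CC)CC)CCC=C(C)C
F2 | step 15 | methyl (3E,5S,6S,7S,8R,10R)-5-hydroxy-8,10-bis(triethylsilyloxy)germacra-3,11(13)-dien-12,6-olid-15-oate | O[C@H]1/C(C(=O)OC)=C\CC[C@@](C)(O[Si](CC)(CC)CC)C[C@@H](O[Si](CC)(CC)CC)[C@H]2C(=C)C(=O)O[C@H]12
F3 | step 15 | methyl (3E,6S,7S,8R,10R)-5-oxo-8,10-bis(triethylsilyloxy)germacra-3,11(13)-dien-12,6-olid-15-oate | O=C1/C(C(=O)OC)=C\CC[C@@](C)(O[Si](CC)(CC)CC)C[C@@H](O[Si](CC)(CC)CC)[C@H]2C(=C)C(=O)O[C@H]12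
F4 | step 16 | methyl (3E,5R,6S,7R,8R)-5,8-dihydroxygermacra-3,10(14),11(13)-trien-12,6-olid-15-oate | O[C@@H]1/C(C(=O)OC)=C\CCC(=C)C[C@@H](O)[C@H]2C(=C)C(=O)O[C@H]12
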